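All constants belong to no real substance; the flask was simulated.

The electrophile is the species to follow in Saturday's and Friday's flasks: whatever has gone from it into the dormant form or into product counts as reacted.

- Saturday's: electrophile 0.10 M; nucleophile 0.150 M (fed, over 20 min); solid base 0.0500 M; time 50 min; the fed solution adds 0.10 times the starting volume
- Friday's: electrophile 0.10 M; nucleophile 0.300 M (fed, over 20 min); solid base 0.0500 M; time 50 min; the fed solution adds 0.10 times the starting volume

- part of the electrophile that has reacted at the end, Saturday's
- part of the electrophile that has reacted at the end, Friday's
- what raising the concentration of nucleophile from its lowest to its highest value here does to the part of the electrophile that has reacted (changes below 5 percentage points count as none) (it rises / it falls / no change)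

    electrophile + nucleophile → acid set free + product (k1 = 0.219 /M/min)
    nucleophile + acid set free ⇌ protonated nucleophile, settled at all times (K2 = 76 /M)
    acid set free + free base ⇌ salt of the base (K3 = 11 /M, k3 = 16.7 /M/min)
    crystals ⇌ acid set free, rate k4*(cs4 - [acid set free]) while solid is left; crystals form when [acid set free] > cs4 (cs4 = 41 mM, k4 = 1.43 /min)
    electrophile ⇌ dormant form (K5 = 2.4, k5 = 0.0314 /min)
    solid base ⇌ free base, rate k6*(cs6 - [free base]) while solid is left; crystals form when [free base] > cs6 (cs6 = 0.089 M, k6 = 0.0365 /min)

I start by comparing rates at one moment. The electrophile leaves for the dormant form with a half-life of 22 min. Attack by the nucleophile is a pseudo-first-order loss at any given nucleophile level, and with Saturday's whole charge present at once its half-life is 21 min, about the same. So I keep both exits. The dormant form also returns, at 0.0131 /min, so that exit leaks back.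

Now the drift. The nucleophile arrives over 20 min, so I count its diluted charge as present for 40.0 min of the 50 min, which gives Saturday's a mean attack rate of 0.0239 /min. With these rates the electrophile falls quickly while the exchange balances, and then the pair of electrophile and dormant form empties slowly, at 0.00493 /min. That leaves 0.145 of the charge as electrophile in Saturday's flask.

The weak link is that full nucleophile level. Each product takes one nucleophile for the attack and sets free one acid, and with the whole diluted charge free the balance would stand at 10.4 protonated to one free acid. That is an upper figure, so I reckon a product as costing a little under two nucleophile. That loss builds up through the run, so I charge one per product on average, taking product as what the balanced pair has given up, 0.507 of the charge. Saturday's attack rate becomes 0.0158 /min. The slow drain, the rate at which electrophile and dormant form together empty once balanced, becomes 0.00365 /min. Saturday's electrophile left is then 0.197, so I commit to 80.3% reacted.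

Friday's flask goes through the same chain: attack 0.0478 /min, slow drain 0.00736 /min, electrophile left 0.0643. Reforged, the attack is 0.0353 /min and the drain 0.00629 /min, leaving 0.0965, so 90.3% reacted. I expect a rise of 10 percentage points.

The forecast, made separately and a little apart from my numbers, says 81%, 90% and it rises, holding that “Acid released is mostly held as protonated nucleophile”. The flasks give 81.0% and 90.1%: it rises, by 9.1 points.

Neither flask is at rest at 50.0 min. Saturday's electrophile and dormant form together hold 66.3% of the charge then and 23.2% at 500 min, a reading of 0.00233 /min, below my slow drain of 0.00365 /min, with 19.0% of its nucleophile left. Friday's pair reads 0.00552 /min against my 0.00629 /min. Product still climbs to 76.8% on Saturday's and 96.1% on Friday's. Reacted electrophile reaches 93.8% and 99.2%, a gap narrowed to 5.4 points.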